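# Gardenin D by late-stage carbonyl-directed C5–H hydroxylation: synthesis design

## The problem

Gardenin D 12 is 5,3'-dihydroxy-6,7,8,4'-tetramethoxyflavone, a 2-aryl-4H-chromen-4-one in which every carbon of ring A carries oxygen and ring B is a 3-hydroxy-4-methoxyphenyl group. The molecule has no stereocentre, so the task is purely one of regiochemistry: six oxygen substituents have to be placed, and the two free phenols (C5–OH on ring A, C3'–OH on ring B) have to be told apart from four methyl ethers. Building ring A with all four oxygens from the start calls for a pentaoxygenated, hexasubstituted benzene and normally ends in a selective demethylation. The sensitive parts are the fully oxygenated ring A, which can be oxidised to a 5,8-quinone once C5–OH is free, the guaiacol-type phenol of ring B, and the pyranone, which opens in hot strong base. Acid is less of a worry, because C6 and C8 carry the same group and a Wessely–Moser ring opening and reclosure would return the same compound. The enabling feature is that the C5 oxygen is the only ring A oxygen peri to the C4 carbonyl: in a 6,7,8-trimethoxyflavone the C5–H is the only C–H of ring A and the only C–H of the molecule that can form a five-membered metallacycle (O=C4–C4a–C5–metal) with the carbonyl oxygen. The carbonyl can therefore direct the introduction of that oxygen as the last bond-forming event on the skeleton.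

## Retrosynthesis

**12 ⇒ 11.** The O–acyl bond at C3' is cut. The ring B phenol cannot face the oxidant of the key step unprotected. An ester is preferred to an ether because it withdraws electron density from ring B and survives a hot trifluoroacetic medium. A benzyl ether would not tolerate that medium, and a methyl ether could not be removed selectively. The forward step is a base-catalysed methanolysis that must leave the methyl ethers, the chelated C5–OH and the pyranone untouched.

**11 ⇒ 9 (through 10).** The C5–O bond is cut. The neighbouring option, cleaving a C5 methyl ether, would need ring A with four oxygens from the outset and so a pentaoxygenated benzene precursor. The C–H cut instead gives flavone 9, whose ring A comes from a trisubstituted benzaldehyde. The oxygenation is placed on 9 and not on ketone 5 or chalcone 7, because those carry a free ortho-phenol (and 7 an oxidisable enone), whereas in 9 the carbonyl is held coplanar with ring A. The forward reaction must deliver oxygen only at C5, leave both electron-rich rings unoxidised, and hold the new phenol as the ester 10 until work-up.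

**9 ⇒ 8.** The same O–acyl bond is cut. The pivalate is installed only after the base-mediated steps, since it would not survive the hydroxide of the condensation.

**8 ⇒ 7.** The O1–C2 bond is cut and the C2=C3 unsaturation removed, giving 2'-hydroxychalcone 7. A Baker–Venkataraman sequence would need an activated ring B acid and two more steps. The forward step is an oxidative cyclisation (oxa-Michael closure and dehydrogenation) that must not halogenate ring B.

**7 ⇒ 5 + 6.** The C2–C3 bond of the future flavone (the enone C=C) is cut. This is the most convergent cut, dividing the skeleton into the ring A ketone 5 and isovanillin 6, both unprotected. The forward step is a Claisen–Schmidt condensation run with both partners as phenoxides.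

**5 ⇒ 3 (through 4).** The aryl–acyl bond (the future C4–C4a) is cut. Phenol 3 has a single free ortho position, and the acylation is asked to go there and not to the other free ring carbon.

**3 ⇒ 1 (through 2).** The phenolic C–O bond is traced back to the formyl C–C bond of aldehyde 1, an inexpensive compound that already has the three contiguous methoxy groups. The forward step is a peracid oxidation with aryl migration, followed by cleavage of formate 2.

## Roads not taken

Alternative 1: The O1–C8a bond is cut. The enol of 1-[3-(benzyloxy)-4-methoxyphenyl]-3-(2,3,4,5-tetramethoxyphenyl)propane-1,3-dione A1 would be cyclised oxidatively, with PhI(OCOCF3)2 and BF3·OEt2 or at an anode, closing ring C to give 3'-(benzyloxy)-5,6,7,8,4'-pentamethoxyflavone A2. One BCl3 treatment of A2 could then remove both the C5 methyl and the benzyl group to give 12.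
- Merits: ring C is built in the key step, all oxygens are installed early, and the endgame demethylation is classical.
- Weak points: the doubly activated CH2 of A1 is the site a trivalent iodine reagent attacks most readily. The arene radical cation of a tetramethoxyarene has several reactive positions. Attack of the enol oxygen at the methoxy-bearing ortho carbon, with loss of methanol, would give a flavone lacking the C5 oxygen. Closure onto ring B is also possible.
- Comparison: the step count is about the same and no ester protecting group is needed, which is an advantage. Against this the chosen plan has a simpler ring A (three methoxy groups, from 1), a site of reaction fixed by the substitution pattern, and an oxidation that is metal-directed and does not depend on arene electronics.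

Alternative 2: The O1–C8a and C4–C4a bonds are cut together. CsF would release 3,4,5,6-tetramethoxybenzyne A4 from 2,3,4,5-tetramethoxy-6-(trimethylsilyl)phenyl trifluoromethanesulfonate A3. The carboxylate of 3-[3-(benzyloxy)-4-methoxyphenyl]prop-2-ynoic acid A5 would add to A4 through oxygen, and attack of the resulting aryl anion on the carboxyl carbon would give 3-[3-(benzyloxy)-4-methoxyphenyl]-1-(2-hydroxy-3,4,5,6-tetramethoxyphenyl)prop-2-yn-1-one A6. A 6-endo cyclisation of A6 would then give A2, followed by the same deprotection as above.
- Merits: two bonds form in one mild, convergent step, the acid A5 is a simple ring B building block, and because A4 is symmetric the insertion has no regiochemical issue. On convergence and mildness this road is better than the chosen one.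
- Weak points: A3 is itself a hexasubstituted benzene that needs a multistep synthesis longer than the whole ring A sequence of the chosen route. A4 is an electron-rich aryne hindered on both sides. Cyclisation of A6 can also take the 5-exo course and close a five-membered ring instead of the pyranone. A selective C5 demethylation is still required.
- Comparison: the chosen plan offers a shorter overall route from cheaper materials and needs no demethylation.

Alternative 3: The C2–C1' bond is cut. 5-(Benzyloxy)-6,7,8-trimethoxy-4H-chromen-4-one A7 and [3-(benzyloxy)-4-methoxyphenyl]boronic acid A8 would be coupled with Pd(OCOCF3)2 (divalent palladium) and O2 or a quinone as terminal oxidant, to give 5,3'-di-O-benzyl Gardenin D A9. One hydrogenolysis of A9 would release 12.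
- Merits: ring B is introduced last, which is the best arrangement for analogues. No oxidant meets a free phenol, and the deprotection of A9 is a single clean step. In modularity this road is superior.
- Weak points: A7 contains the whole difficult ring A with the C5 oxygen already differentiated, so the regiochemical problem is moved into the synthesis of a pentaoxygenated acetophenone and not solved. The coupling can stop at the flavanone oxidation level. Electron-rich boronic acids such as A8 are prone to homocoupling and protodeboronation under oxidative conditions.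
- Comparison: the chosen plan has a much simpler ring A precursor and therefore a shorter linear sequence.

Key step: step 6

## Route

Remark on the chemistry: flavone numbering is used throughout (ring A C5–C8, ring C O1–C4, ring B primed), and the aryl trifluoroacetate 10 is assumed to hydrolyse during the mild aqueous work-up, as aryl trifluoroacetates generally do.

Step 1
Reactants: 1 2,3,4-trimethoxybenzaldehyde
Product: 3 2,3,4-trimethoxyphenol, via 2,3,4-trimethoxyphenyl formate 2 (not isolated)
Conditions: mCPBA, CH2Cl2, 0 °C to rt; aq. Na2SO3/NaHCO3 wash; then K2CO3 (cat.), MeOH, rt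
Reagents that add atoms: mCPBA (3-chloroperoxybenzoic acid), O=C(OO)c1cccc(Cl)c1
Why: Dakin-type oxidation (Baeyer–Villiger oxidation of an aldehyde); the aryl group, made electron-rich by ortho and para methoxy groups, should migrate in preference to hydride, and the labile aryl formate 2 is cleaved by catalytic methanolysis.

Step 2
Reactants: 3 2,3,4-trimethoxyphenol
Product: 5 1-(2-hydroxy-3,4,5-trimethoxyphenyl)ethan-1-one, via difluoroboron chelate 4 (not isolated)
Conditions: AcOH, BF3·OEt2, 90 °C; then H2O, 60 °C
Reagents that add atoms: acetic acid, CC(=O)O
Why: Friedel–Crafts (Fries-type) C-acylation of a phenol; the boron-bound hydroxyl directs the acetyl group to its only free ortho position (C6, para to the 3-methoxy group). The product is captured as the chelate 4, which prevents a second acylation and is hydrolysed by warm water.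

Step 3
Reactants: 5 1-(2-hydroxy-3,4,5-trimethoxyphenyl)ethan-1-one; 6 isovanillin (3-hydroxy-4-methoxybenzaldehyde)
Product: 7 (E)-1-(2-hydroxy-3,4,5-trimethoxyphenyl)-3-(3-hydroxy-4-methoxyphenyl)prop-2-en-1-one
Conditions: KOH (excess), EtOH/H2O, rt; then aq. HCl to pH 4
Reagents that add atoms: none
Why: Claisen–Schmidt condensation; the phenoxide of 6 is meta to the formyl group and so does not deactivate it by conjugation. Dehydration by the E1cB path should give the conjugated E-enone as the thermodynamic isomer.

Step 4
Reactants: 7 (E)-1-(2-hydroxy-3,4,5-trimethoxyphenyl)-3-(3-hydroxy-4-methoxyphenyl)prop-2-en-1-one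
Product: 8 2-(3-hydroxy-4-methoxyphenyl)-6,7,8-trimethoxy-4H-chromen-4-one
Conditions: I2 (10 mol %), DMSO, 120 °C
Reagents that add atoms: none
Why: I2–DMSO oxidative cyclisation of a 2'-hydroxychalcone; 6-endo oxa-Michael closure of O1–C2 is followed by iodine-mediated dehydrogenation across C2–C3, and DMSO reoxidises the HI so that iodine stays catalytic.

Step 5
Reactants: 8 2-(3-hydroxy-4-methoxyphenyl)-6,7,8-trimethoxy-4H-chromen-4-one
Product: 9 2-methoxy-5-(6,7,8-trimethoxy-4-oxo-4H-chromen-2-yl)phenyl pivalate
Conditions: PivCl, Et3N, DMAP (cat.), CH2Cl2, 0 °C to rt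
Reagents that add atoms: pivaloyl chloride, CC(C)(C)C(=O)Cl
Why: DMAP-catalysed O-acylation of the only free hydroxyl in 8; the hindered, electron-withdrawing ester is chosen to survive hot CF3CO2H and to deactivate ring B towards the oxidant of step 6.

Step 6
Reactants: 9 2-methoxy-5-(6,7,8-trimethoxy-4-oxo-4H-chromen-2-yl)phenyl pivalate
Product: 11 5-(5-hydroxy-6,7,8-trimethoxy-4-oxo-4H-chromen-2-yl)-2-methoxyphenyl pivalate (3'-O-pivaloyl Gardenin D), via C5 trifluoroacetate 10 (not isolated)
Conditions: [RuCl2(p-cymene)]2 (5 mol %), PhI(OCOCF3)2 (1.5–2 equiv, in portions), CF3CO2H/(CF3CO)2O, 80 °C; then aq. NaHCO3, rt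
Reagents that add atoms: [bis(trifluoroacetoxy)iodo]benzene, O=C(OI(OC(=O)C(F)(F)F)c1ccccc1)C(F)(F)F; trifluoroacetic acid, OC(=O)C(F)(F)F (the trifluoroacetate pool from which the C5 oxygen is drawn)
Why: The C4 carbonyl oxygen binds the cationic divalent ruthenium trifluoroacetate formed from [RuCl2(p-cymene)]2 in CF3CO2H, and carboxylate-assisted cleavage of the peri C5–H gives a five-membered ruthenacycle through O, C4, C4a and C5. PhI(OCOCF3)2 oxidises this to a tetravalent ruthenium aryl trifluoroacetate, and C–O reductive elimination releases ester 10 and returns divalent ruthenium. The closest known reaction type is the ketone-directed ortho C–H hydroxylation of aryl ketones, which has been carried out at C5 of flavones and chromones under these conditions. No ring is closed in the product and no stereocentre is formed. The selectivity needed is positional: C5–H is the only C–H on ring A and the only one in 9 that can form a five-membered chelate with the carbonyl, since C3–H would need a four-membered ring and the ring B hydrogens are out of reach. (CF3CO)2O keeps the medium dry and holds the new oxygen as the electron-poor ester 10, so the fully oxygenated ring A should not be oxidised on to a quinone; the pivalate protects ring B in the same way. The NaHCO3 work-up should hydrolyse the aryl trifluoroacetate but not the hindered pivalate, leaving the C5–OH of 11 hydrogen-bonded to C4=O.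

Step 7
Reactants: 11 5-(5-hydroxy-6,7,8-trimethoxy-4-oxo-4H-chromen-2-yl)-2-methoxyphenyl pivalate
Product: 12 Gardenin D, 5-hydroxy-2-(3-hydroxy-4-methoxyphenyl)-6,7,8-trimethoxy-4H-chromen-4-one
Conditions: K2CO3 (0.2 equiv), MeOH/THF, rt to 40 °C; then pH 5 buffer
Reagents that add atoms: none
Why: Base-catalysed transesterification (methanolysis) of an aryl ester; the phenoxide leaving group makes the aryl pivalate far more labile than the methyl ethers, and the pyranone should be stable to carbonate in methanol.

## Compound list

1 | 2,3,4-trimethoxybenzaldehyde | COc1ccc(C=O)c(OC)c1OC | starting material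
2 | 2,3,4-trimethoxyphenyl formate | COc1ccc(OC=O)c(OC)c1OC | intermediate
3 | 2,3,4-trimethoxyphenol | COc1ccc(O)c(OC)c1OC | intermediate
4 | difluoroboron chelate of ketone 5 (2,2-difluoro-6,7,8-trimethoxy-4-methyl-1,3,2-benzodioxaborinine with a carbonyl O→B dative bond) | CC1=[O+][B-](F)(F)Oc2c(OC)c(OC)c(OC)cc21 | intermediate
5 | 1-(2-hydroxy-3,4,5-trimethoxyphenyl)ethan-1-one | CC(=O)c1cc(OC)c(OC)c(OC)c1O | intermediate
6 | isovanillin (3-hydroxy-4-methoxybenzaldehyde) | COc1ccc(C=O)cc1O | starting material
7 | (E)-1-(2-hydroxy-3,4,5-trimethoxyphenyl)-3-(3-hydroxy-4-methoxyphenyl)prop-2-en-1-one | COc1ccc(/C=C/C(=O)c2cc(OC)c(OC)c(OC)c2O)cc1O | intermediate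
8 | 2-(3-hydroxy-4-methoxyphenyl)-6,7,8-trimethoxy-4H-chromen-4-one | COc1ccc(-c2cc(=O)c3cc(OC)c(OC)c(OC)c3o2)cc1O | intermediate
9 | 2-methoxy-5-(6,7,8-trimethoxy-4-oxo-4H-chromen-2-yl)phenyl pivalate | COc1ccc(-c2cc(=O)c3cc(OC)c(OC)c(OC)c3o2)cc1OC(=O)C(C)(C)C | intermediate
10 | 6,7,8-trimethoxy-2-[4-methoxy-3-(pivaloyloxy)phenyl]-4-oxo-4H-chromen-5-yl trifluoroacetate | COc1ccc(-c2cc(=O)c3c(OC(=O)C(F)(F)F)c(OC)c(OC)c(OC)c3o2)cc1OC(=O)C(C)(C)C | intermediate
11 | 5-(5-hydroxy-6,7,8-trimethoxy-4-oxo-4H-chromen-2-yl)-2-methoxyphenyl pivalate (3'-O-pivaloyl Gardenin D) | COc1ccc(-c2cc(=O)c3c(O)c(OC)c(OC)c(OC)c3o2)cc1OC(=O)C(C)(C)C | intermediate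
12 | Gardenin D, 5-hydroxy-2-(3-hydroxy-4-methoxyphenyl)-6,7,8-trimethoxy-4H-chromen-4-one | COc1ccc(-c2cc(=O)c3c(O)c(OC)c(OC)c(OC)c3o2)cc1O | target

## Step count and risk

Total: 7 steps. Longest linear sequence: 7 steps (1 to 12); isovanillin 6 enters at step 3.

**Step 6 (key step).** Cyclometalation may be slow, because C5–H is flanked by the C6 methoxy group and the carbonyl is partly protonated in CF3CO2H. Non-directed oxidation of the very electron-rich ring A by the trivalent iodine reagent may then dominate, with radical-cation formation and oxidative demethylation towards quinones. Lesser risks are acyl exchange at the pivalate and ester-directed metalation at C2'. Within the same disconnection the oxidant can be changed to K2S2O8, or the catalyst to Pd(OCOCF3)2 (divalent palladium). The fallback that changes the approach gives up the C–H oxygenation; it sets out from 5 and returns at 12. Bromination of 5 at its only free ring carbon (N-bromosuccinimide, MeCN) should give 1-(2-bromo-6-hydroxy-3,4,5-trimethoxyphenyl)ethan-1-one F1. Copper-mediated methoxylation (NaOMe, CuBr, MeOH/DMF, reflux) should then give 1-(2-hydroxy-3,4,5,6-tetramethoxyphenyl)ethan-1-one F2. Claisen–Schmidt condensation with 6 (KOH, EtOH) should give (E)-1-(2-hydroxy-3,4,5,6-tetramethoxyphenyl)-3-(3-hydroxy-4-methoxyphenyl)prop-2-en-1-one F3, and I2–DMSO closure should give 2-(3-hydroxy-4-methoxyphenyl)-5,6,7,8-tetramethoxy-4H-chromen-4-one F4. BCl3 (CH2Cl2, −78 to 0 °C) should cleave only the C5 methyl ether, the one that can chelate boron together with C4=O, and so give 12.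

**Step 2.** Acylation may occur at C5 of 3 (ortho to the 4-methoxy group) instead of C6, and the Lewis acid may cleave a methyl ether at 90 °C. The fallback removes the regiochemical question by symmetry; it sets out from 3 and returns at 5. O-Methylation (MeI, K2CO3, acetone) should give 1,2,3,4-tetramethoxybenzene F5, whose two free positions are equivalent. Friedel–Crafts acetylation (AcCl, AlCl3, CH2Cl2) should give 1-(2,3,4,5-tetramethoxyphenyl)ethan-1-one F6. The methoxy group ortho to the carbonyl would then be cleaved by chelation-controlled demethylation, with AlCl3 in the same flask or with BCl3 separately, to give 5.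

**Step 3.** The condensation may remain incomplete, because both partners react as phenoxides, and Cannizzaro disproportionation of 6 may compete over long reaction times. The fallback masks the ring B phenol before the condensation; it sets out from 6 and returns at 8. Benzylation (BnBr, K2CO3, DMF) should give 3-(benzyloxy)-4-methoxybenzaldehyde F7. Condensation with 5 (KOH, EtOH) should give (E)-3-[3-(benzyloxy)-4-methoxyphenyl]-1-(2-hydroxy-3,4,5-trimethoxyphenyl)prop-2-en-1-one F8. I2–DMSO closure should give 2-[3-(benzyloxy)-4-methoxyphenyl]-6,7,8-trimethoxy-4H-chromen-4-one F9, and hydrogenolysis (H2, Pd/C, EtOAc) should give 8.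

**Step 4.** Electrophilic iodination or oxidative degradation of the free guaiacol-type ring B may occur at 120 °C, or the reaction may stall at the flavanone oxidation level. The fallback separates cyclisation from oxidation and protects the phenol in between; it sets out from 7 and returns at 9. NaOAc in refluxing EtOH should isomerise 7 to racemic 2-(3-hydroxy-4-methoxyphenyl)-6,7,8-trimethoxychroman-4-one F10. Pivaloylation (PivCl, Et3N, DMAP) should give racemic 2-methoxy-5-(6,7,8-trimethoxy-4-oxochroman-2-yl)phenyl pivalate F11, and dehydrogenation with DDQ in refluxing dioxane should give 9.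

## Further compounds

F1 | step 6 | 1-(2-bromo-6-hydroxy-3,4,5-trimethoxyphenyl)ethan-1-one | CC(=O)c1c(Br)c(OC)c(OC)c(OC)c1O
F2 | step 6 | 1-(2-hydroxy-3,4,5,6-tetramethoxyphenyl)ethan-1-one | CC(=O)c1c(OC)c(OC)c(OC)c(OC)c1O
F3 | step 6 | (E)-1-(2-hydroxy-3,4,5,6-tetramethoxyphenyl)-3-(3-hydroxy-4-methoxyphenyl)prop-2-en-1-one | COc1ccc(/C=C/C(=O)c2c(OC)c(OC)c(OC)c(OC)c2O)cc1O
F4 | step 6 | 2-(3-hydroxy-4-methoxyphenyl)-5,6,7,8-tetramethoxy-4H-chromen-4-one | COc1ccc(-c2cc(=O)c3c(OC)c(OC)c(OC)c(OC)c3o2)cc1O
F5 | step 2 | 1,2,3,4-tetramethoxybenzene | COc1ccc(OC)c(OC)c1OC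
F6 | step 2 | 1-(2,3,4,5-tetramethoxyphenyl)ethan-1-one | CC(=O)c1cc(OC)c(OC)c(OC)c1OC
F7 | step 3 | 3-(benzyloxy)-4-methoxybenzaldehyde | COc1ccc(C=O)cc1OCc1ccccc1
F8 | step 3 | (E)-3-[3-(benzyloxy)-4-methoxyphenyl]-1-(2-hydroxy-3,4,5-trimethoxyphenyl)prop-2-en-1-one | COc1ccc(/C=C/C(=O)c2cc(OC)c(OC)c(OC)c2O)cc1OCc1ccccc1
F9 | step 3 | 2-[3-(benzyloxy)-4-methoxyphenyl]-6,7,8-trimethoxy-4H-chromen-4-one | COc1ccc(-c2cc(=O)c3cc(OC)c(OC)c(OC)c3o2)cc1OCc1ccccc1
F10 | step 4 | racemic 2-(3-hydroxy-4-methoxyphenyl)-6,7,8-trimethoxychroman-4-one | COc1ccc(C2CC(=O)c3cc(OC)c(OC)c(OC)c3O2)cc1O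
F11 | step 4 | racemic 2-methoxy-5-(6,7,8-trimethoxy-4-oxochroman-2-yl)phenyl pivalate | COc1ccc(C2CC(=O)c3cc(OC)c(OC)c(OC)c3O2)cc1OC(=O)C(C)(C)C
A1 | alternative 1 | 1-[3-(benzyloxy)-4-methoxyphenyl]-3-(2,3,4,5-tetramethoxyphenyl)propane-1,3-dione | COc1ccc(C(=O)CC(=O)c2cc(OC)c(OC)c(OC)c2OC)cc1OCc1ccccc1
A2 | alternative 1 | 3'-(benzyloxy)-5,6,7,8,4'-pentamethoxyflavone | COc1ccc(-c2cc(=O)c3c(OC)c(OC)c(OC)c(OC)c3o2)cc1OCc1ccccc1
A3 | alternative 2 | 2,3,4,5-tetramethoxy-6-(trimethylsilyl)phenyl trifluoromethanesulfonate | COc1c(OC)c(OC)c([Si](C)(C)C)c(OS(=O)(=O)C(F)(F)F)c1OC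
A4 | alternative 2 | 3,4,5,6-tetramethoxybenzyne | COC1=C(OC)C(OC)=C(OC)C#C1
A5 | alternative 2 | 3-[3-(benzyloxy)-4-methoxyphenyl]prop-2-ynoic acid | COc1ccc(C#CC(=O)O)cc1OCc1ccccc1
A6 | alternative 2 | 3-[3-(benzyloxy)-4-methoxyphenyl]-1-(2-hydroxy-3,4,5,6-tetramethoxyphenyl)prop-2-yn-1-one | COc1ccc(C#CC(=O)c2c(O)c(OC)c(OC)c(OC)c2OC)cc1OCc1ccccc1
A7 | alternative 3 | 5-(benzyloxy)-6,7,8-trimethoxy-4H-chromen-4-one | O=c1ccoc2c(OC)c(OC)c(OC)c(OCc3ccccc3)c12
A8 | alternative 3 | [3-(benzyloxy)-4-methoxyphenyl]boronic acid | COc1ccc(B(O)O)cc1OCc1ccccc1
A9 | alternative 3 | 5,3'-di-O-benzyl Gardenin D | COc1ccc(-c2cc(=O)c3c(OCc4ccccc4)c(OC)c(OC)c(OC)c3o2)cc1OCc1ccccc1
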